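The synthesis disconnects the fully substituted C2 of the dihydropyran ring at O1–C2 and, one atom further out, at C1'–C2'. C2 is bonded to O1, C3, a methyl group and C1' and carries no hydrogen. An alkylpalladium generated at C1' by oxypalladation therefore has no β-hydride to lose and lasts long enough to be carbonylated. One operation thus closes the dihydropyran ring, sets the only stereocentre and installs an ester handle for the chain. The precursor is an achiral, easily made phenol: free C8a hydroxyl, 3-methylbut-3-enyl arm at C4a, methyl at C8, silylated O6. The triene is attached afterwards by Negishi coupling (C2'–C3'), and the C5 aldehyde is introduced last.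

Key step: step 6

Remark on numbering: chroman numbering (O1 to C8a) and side-chain numbering (C1' onward) are also used for the atoms of earlier intermediates that end up at these positions.
Remark on descriptors: the ester, alcohol, iodide and zinc reagent are 2S, while the coupled chromans and the target are 2R. The spatial arrangement at C2 never changes; C1' simply outranks C3 only while C2' carries O, I or Zn.
Assumption: the (S,S)-ligand is taken to give the 2S ester, by analogy with the sense of induction known for this reaction class. If the sense is opposite, the antipodal ligand is used and nothing else changes. The ligand is a known compound used in catalytic amount and is not counted in the steps.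

Step 1
Reactants: 1 2-methylhydroquinone
Product: 2 2-methyl-4-(triisopropylsilyloxy)phenol
Conditions: TIPSCl (1.0 equiv), imidazole (2.2 equiv), DMF, 0 °C → rt
Reagents that add atoms: chlorotriisopropylsilane, CC(C)[Si](Cl)(C(C)C)C(C)C
Why: Imidazole-promoted silyl ether formation is sterically governed, so the bulky chlorosilane should take the hydroxyl flanked by two ring hydrogens rather than the one next to the methyl group, and one equivalent limits double silylation.

Step 2
Reactants: 2 2-methyl-4-(triisopropylsilyloxy)phenol
Product: 3 2-hydroxy-3-methyl-5-(triisopropylsilyloxy)benzaldehyde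
Conditions: MgCl2 (anhydrous, 2 equiv), Et3N (4 equiv), (CH2O)n (6 equiv), MeCN, reflux; cold 1 M HCl
Reagents that add atoms: paraformaldehyde (as formaldehyde), C=O
Why: In this Casnati–Skattebøl ortho-formylation, magnesium bound to the free phenol oxygen delivers formaldehyde to the only open ortho carbon (the future C4a), hydride transfer to a second formaldehyde raises the product to the aldehyde level, and the silylated oxygen cannot direct.

Step 3
Reactants: 3 2-hydroxy-3-methyl-5-(triisopropylsilyloxy)benzaldehyde; 4 1-(triphenylphosphoranylidene)propan-2-one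
Product: 5 (E)-4-[2-hydroxy-3-methyl-5-(triisopropylsilyloxy)phenyl]but-3-en-2-one
Conditions: toluene, 80 °C
Reagents that add atoms: none
Why: A Wittig olefination with a stabilised ylide is too weakly basic to be disturbed by the free phenol and should give the E-enone, whose geometry does not matter because the alkene is saturated next.

Step 4
Reactants: 5 (E)-4-[2-hydroxy-3-methyl-5-(triisopropylsilyloxy)phenyl]but-3-en-2-one
Product: 6 4-[2-hydroxy-3-methyl-5-(triisopropylsilyloxy)phenyl]butan-2-one
Conditions: H2 (1 atm), Pd/C (10 wt %), EtOAc, rt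
Reagents that add atoms: none
Why: Heterogeneous catalytic hydrogenation saturates the conjugated alkene much faster than it touches the ketone, the arene or the silyl ether, and any cyclic hemiketal form of 6 stays in equilibrium with the open ketone.

Step 5
Reactants: 6 4-[2-hydroxy-3-methyl-5-(triisopropylsilyloxy)phenyl]butan-2-one
Product: 7 2-methyl-6-(3-methylbut-3-enyl)-4-(triisopropylsilyloxy)phenol
Conditions: MePPh3Br (3.5 equiv), KOtBu (3.3 equiv), THF, 0 °C → rt; aq. NH4Cl
Reagents that add atoms: methyltriphenylphosphonium bromide, C[P+](c1ccccc1)(c1ccccc1)c1ccccc1.[Br-]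
Why: In this Wittig methylenation with excess non-stabilised ylide the first equivalent only deprotonates the phenol, the rest converts the methyl ketone into the 1,1-disubstituted alkene, and keeping the salt in excess over the base leaves no free alkoxide to attack silicon.

Step 6
Reactants: 7 2-methyl-6-(3-methylbut-3-enyl)-4-(triisopropylsilyloxy)phenol
Product: 10 methyl 2-[(2S)-2,8-dimethyl-6-(triisopropylsilyloxy)chroman-2-yl]acetate, via alkylpalladium trifluoroacetate 8 (not isolated), via acylpalladium trifluoroacetate 9 (not isolated)
Conditions: Pd(OCOCF3)2 (5 mol %), (S,S)-Bn-BOXAX [(aS)-2,2'-bis((4S)-4-benzyl-4,5-dihydrooxazol-2-yl)-1,1'-binaphthyl, 20 mol %], p-benzoquinone (4 equiv), CO (1 atm), MeOH, rt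
Reagents that add atoms: carbon monoxide, [C-]#[O+]; methanol, CO; Pd(OCOCF3)2, O=C(O[Pd]OC(=O)C(F)(F)F)C(F)(F)F (palladium and trifluoroacetate carried by intermediates 8 and 9 only)
Why: The bis(oxazoline)-bound divalent palladium coordinates one face of the 1,1-disubstituted alkene of 7 and the C8a hydroxyl adds to the substituted alkene carbon (intramolecular Wacker-type oxypalladation), which forms O1–C2 and closes the dihydropyran ring in the 6-exo-trig mode to give 8. In 8 the only carbon β to the metal is the hydrogen-free C2, so β-hydride elimination has nothing to act on and CO inserts into the C1'–Pd bond (C1'–C2', giving 9); methanolysis of 9 releases ester 10 together with zerovalent palladium, and p-benzoquinone reoxidises the metal to its divalent form so that the cycle restarts. The closest known reaction type is the enantioselective domino Wacker cyclisation–carbonylation–methoxylation of 2-(3-methylbut-3-enyl)phenols to 2-methylchroman-2-ylacetates. The C2 stereocentre is controlled by the ligand alone: its twofold-symmetric binaphthyl pocket tells the small methyl group apart from the chain that loops back to the coordinated phenol oxygen, and the (S,S)-ligand is expected to lead to the 2S ester. The step needs regioselectivity for exo attack at the substituted carbon over 7-endo attack, secured by the Markovnikov polarisation of the alkene and the two-carbon tether, and chemoselectivity against oxidation of the electron-rich arene, secured by the silyl cap on O6 that blocks quinone formation. Carbonylation must also outrun alkene migration, which the CO atmosphere, the weakly coordinating trifluoroacetate and the excess of ligand are chosen to favour.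

Step 7
Reactants: 10 methyl 2-[(2S)-2,8-dimethyl-6-(triisopropylsilyloxy)chroman-2-yl]acetate
Product: 11 2-[(2S)-2,8-dimethyl-6-(triisopropylsilyloxy)chroman-2-yl]ethanol
Conditions: LiAlH4 (1.2 equiv), Et2O, 0 °C; then Na2SO4·10H2O
Reagents that add atoms: none
Why: Hydride reduction of the ester gives the primary alcohol, the quaternary C2 cannot epimerise, and the aryl triisopropylsilyl ether is stable to LiAlH4 at this temperature.

Step 8
Reactants: 11 2-[(2S)-2,8-dimethyl-6-(triisopropylsilyloxy)chroman-2-yl]ethanol
Product: 12 (2S)-2-(2-iodoethyl)-2,8-dimethyl-6-(triisopropylsilyloxy)chroman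
Conditions: PPh3 (1.3 equiv), imidazole (1.5 equiv), I2 (1.3 equiv), CH2Cl2, 0 °C → rt
Reagents that add atoms: iodine, II
Why: The Appel-type iodination activates the primary hydroxyl as an oxyphosphonium ion that iodide displaces by SN2 at the unhindered C2' under nearly neutral conditions, which spare the silyl ether and the chroman.

Step 9
Reactants: 13 propyne; 14 geranyl bromide
Product: 16 (E)-6,10-dimethylundeca-5,9-dien-1-yne, via 1,3-dilithiopropyne 15 (not isolated)
Conditions: 13 (1.5 equiv), n-BuLi (3.0 equiv), TMEDA, Et2O–hexane, −78 °C → rt; then 14, 0 °C → rt; H2O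
Reagents that add atoms: n-butyllithium, [Li]CCCC (lithium carried by intermediate 15 only)
Why: In this propargylic dianion alkylation the sp3 terminus of 15 is the more nucleophilic one and displaces the primary allylic bromide by direct SN2 without allylic transposition, so the E alkene of 14 is kept and the acetylide end is simply protonated on work-up.

Step 10
Reactants: 16 (E)-6,10-dimethylundeca-5,9-dien-1-yne
Product: 18 (1E,5E)-1-iodo-2,6,10-trimethylundeca-1,5,9-triene, via alkenyldimethylalane 17 (not isolated)
Conditions: AlMe3 (2 equiv), Cp2ZrCl2 (0.25 equiv), CH2Cl2, 0 °C → rt; then I2 (1.2 equiv), THF, −30 °C → 0 °C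
Reagents that add atoms: trimethylaluminium, C[Al](C)C; iodine, II
Why: The zirconium-catalysed Negishi carboalumination adds methyl and aluminium syn across the terminal alkyne with aluminium at the terminal carbon, iodinolysis proceeds with retention to fix the E geometry of the future C3'–C4' alkene, and the trisubstituted alkenes are inert.

Step 11
Reactants: 12 (2S)-2-(2-iodoethyl)-2,8-dimethyl-6-(triisopropylsilyloxy)chroman; 18 (1E,5E)-1-iodo-2,6,10-trimethylundeca-1,5,9-triene
Product: 20 (2R)-2,8-dimethyl-2-[(3E,7E)-4,8,12-trimethyltrideca-3,7,11-trienyl]-6-(triisopropylsilyloxy)chroman, via alkylzinc iodide 19 (not isolated)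
Conditions: 12, Zn dust (3 equiv, activated with BrCH2CH2Br and Me3SiCl), LiCl (1.5 equiv), THF, 40 °C; then 18 (0.9 equiv), PdCl2(dppf) (5 mol %), THF, rt → 40 °C
Reagents that add atoms: zinc, [Zn] (carried by intermediate 19 only)
Why: Direct zinc insertion into the primary C–I bond is followed by a Negishi sp3–sp2 coupling, in which the alkenyl iodide reacts with retention of geometry, the wide-bite dppf ligand speeds reductive elimination over β-hydride elimination, and the aryloxy group of 19 sits on the γ-carbon (C2), too far away for β-elimination.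

Step 12
Reactants: 20 (2R)-2,8-dimethyl-2-[(3E,7E)-4,8,12-trimethyltrideca-3,7,11-trienyl]-6-(triisopropylsilyloxy)chroman
Product: 21 (2R)-2,8-dimethyl-2-[(3E,7E)-4,8,12-trimethyltrideca-3,7,11-trienyl]chroman-6-ol, (R)-δ-tocotrienol
Conditions: Bu4NF (1.2 equiv), AcOH (1.2 equiv), THF, 0 °C, argon
Reagents that add atoms: none
Why: Fluoride-induced desilylation of the aryl silyl ether is fast and leaves the acid-sensitive triene untouched, and the acetic acid buffer protonates the chromanoxide at once so that it is not lost to air oxidation.

Step 13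
Reactants: 21 (R)-δ-tocotrienol
Product: 22 (2R)-6-hydroxy-2,8-dimethyl-2-[(3E,7E)-4,8,12-trimethyltrideca-3,7,11-trienyl]chroman-5-carbaldehyde
Conditions: MgCl2 (anhydrous, 2 equiv), Et3N (4 equiv), (CH2O)n (5 equiv), THF, reflux, argon; 1 M HCl, 0 °C
Reagents that add atoms: paraformaldehyde (as formaldehyde), C=O
Why: This Casnati–Skattebøl ortho-formylation is directed by the freed C6 hydroxyl, and C5 should be preferred over C7 because the fused dihydropyran ring gives the C5–C6 bond the higher double-bond character (Mills–Nixon-type bond fixation) and C7 is crowded by the C8 methyl group, while the chelated aldehyde deactivates the ring towards a second attack and the basic medium spares the triene and C2.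

Compound list
1 | 2-methylhydroquinone | Cc1cc(O)ccc1O | starting material
2 | 2-methyl-4-(triisopropylsilyloxy)phenol | Cc1cc(O[Si](C(C)C)(C(C)C)C(C)C)ccc1O | intermediate
3 | 2-hydroxy-3-methyl-5-(triisopropylsilyloxy)benzaldehyde | Cc1cc(O[Si](C(C)C)(C(C)C)C(C)C)cc(C=O)c1O | intermediate
4 | 1-(triphenylphosphoranylidene)propan-2-one | CC(=O)C=P(c1ccccc1)(c1ccccc1)c1ccccc1 | starting material
5 | (E)-4-[2-hydroxy-3-methyl-5-(triisopropylsilyloxy)phenyl]but-3-en-2-one | CC(=O)/C=C/c1cc(O[Si](C(C)C)(C(C)C)C(C)C)cc(C)c1O | intermediate
6 | 4-[2-hydroxy-3-methyl-5-(triisopropylsilyloxy)phenyl]butan-2-one | CC(=O)CCc1cc(O[Si](C(C)C)(C(C)C)C(C)C)cc(C)c1O | intermediate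
7 | 2-methyl-6-(3-methylbut-3-enyl)-4-(triisopropylsilyloxy)phenol | C=C(C)CCc1cc(O[Si](C(C)C)(C(C)C)C(C)C)cc(C)c1O | intermediate
8 | C1'-alkylpalladium trifluoroacetate of the closed chroman (chiral ligand on palladium not drawn) | O=C(O[Pd]C[C@]1(C)CCc2cc(O[Si](C(C)C)(C(C)C)C(C)C)cc(C)c2O1)C(F)(F)F | intermediate
9 | C2'-acylpalladium trifluoroacetate after CO insertion (chiral ligand on palladium not drawn) | O=C(O[Pd]C(=O)C[C@]1(C)CCc2cc(O[Si](C(C)C)(C(C)C)C(C)C)cc(C)c2O1)C(F)(F)F | intermediate
10 | methyl 2-[(2S)-2,8-dimethyl-6-(triisopropylsilyloxy)chroman-2-yl]acetate | COC(=O)C[C@]1(C)CCc2cc(O[Si](C(C)C)(C(C)C)C(C)C)cc(C)c2O1 | intermediate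
11 | 2-[(2S)-2,8-dimethyl-6-(triisopropylsilyloxy)chroman-2-yl]ethanol | OCC[C@]1(C)CCc2cc(O[Si](C(C)C)(C(C)C)C(C)C)cc(C)c2O1 | intermediate
12 | (2S)-2-(2-iodoethyl)-2,8-dimethyl-6-(triisopropylsilyloxy)chroman | ICC[C@]1(C)CCc2cc(O[Si](C(C)C)(C(C)C)C(C)C)cc(C)c2O1 | intermediate
13 | propyne | CC#C | starting material
14 | geranyl bromide | CC(C)=CCC/C(C)=C/CBr | starting material
15 | 1,3-dilithiopropyne | [Li]CC#C[Li] | intermediate
16 | (E)-6,10-dimethylundeca-5,9-dien-1-yne | C#CCC/C=C(\C)CCC=C(C)C | intermediate
17 | [(1E,5E)-2,6,10-trimethylundeca-1,5,9-trienyl]dimethylalane | C[Al](C)/C=C(\C)CC/C=C(\C)CCC=C(C)C | intermediate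
18 | (1E,5E)-1-iodo-2,6,10-trimethylundeca-1,5,9-triene | I/C=C(\C)CC/C=C(\C)CCC=C(C)C | intermediate
19 | 2-[(2S)-2,8-dimethyl-6-(triisopropylsilyloxy)chroman-2-yl]ethylzinc iodide | I[Zn]CC[C@]1(C)CCc2cc(O[Si](C(C)C)(C(C)C)C(C)C)cc(C)c2O1 | intermediate
20 | (2R)-2,8-dimethyl-2-[(3E,7E)-4,8,12-trimethyltrideca-3,7,11-trienyl]-6-(triisopropylsilyloxy)chroman | CC(C)=CCC/C(C)=C/CC/C(C)=C/CC[C@]1(C)CCc2cc(O[Si](C(C)C)(C(C)C)C(C)C)cc(C)c2O1 | intermediate
21 | (R)-δ-tocotrienol, (2R)-2,8-dimethyl-2-[(3E,7E)-4,8,12-trimethyltrideca-3,7,11-trienyl]chroman-6-ol | CC(C)=CCC/C(C)=C/CC/C(C)=C/CC[C@]1(C)CCc2cc(O)cc(C)c2O1 | intermediate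
22 | (2R)-6-hydroxy-2,8-dimethyl-2-[(3E,7E)-4,8,12-trimethyltrideca-3,7,11-trienyl]chroman-5-carbaldehyde | CC(C)=CCC/C(C)=C/CC/C(C)=C/CC[C@]1(C)CCc2c(C=O)c(O)cc(C)c2O1 | target

Total step count: 13. Longest linear sequence: 11 (steps 1–8 and 11–13). Alkenyl iodide 18 is made in parallel in two steps (9 and 10).

Steps most likely to fail

Risk 1, step 6. Enantioface selection may fall short, because the arene of 7 carries only hydrogen at C5 next to the tether and may sit loosely in the ligand pocket. Alkene migration may also drain material. The fallback replaces catalyst control by classical resolution and sets out from 10 of whatever enantiomeric purity is obtained. Me3SnOH in 1,2-dichloroethane at 80 °C should cleave the methyl ester without harming the aryl silyl ether and give 2-[(2S)-2,8-dimethyl-6-(triisopropylsilyloxy)chroman-2-yl]acetic acid F1. Crystallisation with (S)-1-phenylethylamine from ethyl acetate–hexane to constant rotation should give the diastereomerically pure (S)-1-phenylethylammonium carboxylate F2. The antipodal amine is taken if it forms the less soluble salt with the 2S acid. Partition between ether and cold aqueous citric acid returns F1, and LiAlH4 in Et2O at 0 °C reduces it to 11, where the route is rejoined.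

Risk 2, step 13. Attack at C7 may compete with attack at C5, and a second formylation may follow. The fallback exchanges the magnesium-templated formaldehyde transfer for halogenation and halogen–lithium exchange and sets out from 21. N-Bromosuccinimide (1.0 equiv) in CH2Cl2 at −78 °C in the dark should brominate the strongly activated ring at C5 faster than it reaches the trisubstituted alkenes. Its more charge-developed transition state should also respond more strongly to the bond fixation. The product, (2R)-5-bromo-δ-tocotrienol F3, is freed from any C7 isomer at this stage. t-BuLi (3.2 equiv) in THF at −78 °C removes the phenolic proton and exchanges bromine for lithium to give the O6,C5-dilithio species F4. DMF followed by cold aqueous NH4Cl converts it into 22.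

Risk 3, step 11. Zinc insertion may stall, the zinc reagent may be protonated, and β-hydride elimination after transmetalation may erode the coupling. The fallback moves to a B-alkyl Suzuki–Miyaura coupling and sets out from 12 and 18. t-BuLi (2.1 equiv) in Et2O at −78 °C converts 12 into the primary alkyllithium F5. B-Methoxy-9-borabicyclo[3.3.1]nonane captures it as the lithium B-alkyl-B-methoxyborinate F6. Addition of 18, PdCl2(dppf), aqueous K3PO4 and DMF to the same flask at rt should give 20.

Further compounds
F1 | step 6 | 2-[(2S)-2,8-dimethyl-6-(triisopropylsilyloxy)chroman-2-yl]acetic acid | OC(=O)C[C@]1(C)CCc2cc(O[Si](C(C)C)(C(C)C)C(C)C)cc(C)c2O1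
F2 | step 6 | (S)-1-phenylethylammonium 2-[(2S)-2,8-dimethyl-6-(triisopropylsilyloxy)chroman-2-yl]acetate | C[C@H]([NH3+])c1ccccc1.[O-]C(=O)C[C@]1(C)CCc2cc(O[Si](C(C)C)(C(C)C)C(C)C)cc(C)c2O1
F3 | step 13 | (2R)-5-bromo-2,8-dimethyl-2-[(3E,7E)-4,8,12-trimethyltrideca-3,7,11-trienyl]chroman-6-ol | CC(C)=CCC/C(C)=C/CC/C(C)=C/CC[C@]1(C)CCc2c(Br)c(O)cc(C)c2O1
F4 | step 13 | lithium 5-lithio-δ-tocotrienol-6-olate (C2 as in 21) | CC(C)=CCC/C(C)=C/CC/C(C)=C/CC[C@]1(C)CCc2c([Li])c(O[Li])cc(C)c2O1
F5 | step 11 | 2-[2,8-dimethyl-6-(triisopropylsilyloxy)chroman-2-yl]ethyllithium (C2 arranged as in 12) | [Li]CC[C@]1(C)CCc2cc(O[Si](C(C)C)(C(C)C)C(C)C)cc(C)c2O1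
F6 | step 11 | lithium B-methoxy-B-{2-[2,8-dimethyl-6-(triisopropylsilyloxy)chroman-2-yl]ethyl}-9-borabicyclo[3.3.1]nonanate (C2 arranged as in 12) | [Li+].CO[B-]1(CC[C@]2(C)CCc3cc(O[Si](C(C)C)(C(C)C)C(C)C)cc(C)c3O2)C2CCCC1CCC2
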